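**Retrosynthetic overview**

1. The C15 methyl succinate and the C19 isovalerate are cut back to a 2α-silyloxy-15,19-diol. C14–C15 comes from a Horner–Wadsworth–Emmons reaction on a C13 methyl ketone, and the 2α-OH from hydroboration of a C2=C3 alkene made from a C3 ketone.
2. The strategy rests on C4 of ring A: it is quaternary, carries the C18 methyl and the oxidised C19, and sits next to C3. It can therefore be the radical carbon of an α-methyl β-keto ester (C3 ketone, C19 ester).
3. Key disconnection: C4–C5 and C9–C10, opened together to an acyclic E,E-dienyl keto ester whose C5=C10 and C8=C9 alkenes take the radical. Ring A closes first and ring B second in the same operation. The copper-mediated termination leaves the alkene mainly at C8=C17, and one isomerisation step then moves it to C7=C8.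
4. The absolute configuration comes from an 8-phenylmenthyl ester at C19. The acyclic precursor comes from geranylacetone ketal (allylic oxidation, bromide) and the dianion of 8-phenylmenthyl 2-methylacetoacetate.

Key step: step 6

Assumption: the (−)-8-phenylmenthyl ester is taken to shield the face of the C4 radical that leads to the 4β-ester, 5α-H, 10β-methyl series drawn; should the sense prove opposite, (+)-8-phenylmenthol replaces 6 with no other change. Labdane numbering is used for all bicyclic compounds.

**Route**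

Step 1
Reactants: 1 geranylacetone
Product: 2 geranylacetone ethylene ketal, 2-[(3E)-4,8-dimethylnona-3,7-dienyl]-2-methyl-1,3-dioxolane
Conditions: ethylene glycol, PPTS (cat.), benzene, reflux, Dean–Stark
Reagents that add atoms: ethylene glycol OCCO
Why: Acid-catalysed ketalisation driven by azeotropic removal of water; the weak acid leaves both trisubstituted alkenes in place, and the dioxolane masks the ketone against the bases and hydride sources used up to step 10.

Step 2
Reactants: 2 geranylacetone ethylene ketal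
Product: 3 (2E,6E)-2,6-dimethyl-9-(2-methyl-1,3-dioxolan-2-yl)nona-2,6-dien-1-ol
Conditions: SeO2 (cat.), t-BuOOH, CH2Cl2, 0 °C to rt
Reagents that add atoms: tert-butyl hydroperoxide CC(C)(C)OO
Why: Catalytic SeO2 allylic oxidation (ene reaction, then [2,3]-sigmatropic shift) attacks the terminal isopropylidene group, the most accessible alkene, and hydroxylates its E-methyl, so the new trisubstituted alkene should be E; the reaction is stopped at partial conversion to limit over-oxidation.

Step 3
Reactants: 3 allylic alcohol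
Product: 4 2-[(3E,7E)-9-bromo-4,8-dimethylnona-3,7-dienyl]-2-methyl-1,3-dioxolane
Conditions: CBr4, PPh3, CH2Cl2, 0 °C
Reagents that add atoms: carbon tetrabromide BrC(Br)(Br)Br
Why: Appel reaction; bromide displaces the alkoxyphosphonium group under neutral conditions, which should keep both the alkene geometry and the ketal.

Step 4
Reactants: 5 ethyl 2-methylacetoacetate; 6 (−)-8-phenylmenthol
Product: 7 (−)-8-phenylmenthyl 2-methyl-3-oxobutanoate (both C2 epimers)
Conditions: DMAP (cat.), toluene, reflux, EtOH distilled off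
Reagents that add atoms: none
Why: DMAP-catalysed transesterification of a β-keto ester (through the acylketene), driven by removal of ethanol; the epimeric α-carbon is of no consequence because it becomes the radical carbon.

Step 5
Reactants: 7 8-phenylmenthyl 2-methylacetoacetate; 4 allylic bromide
Product: 9 (−)-8-phenylmenthyl (6E,10E)-2,6,10-trimethyl-13-(2-methyl-1,3-dioxolan-2-yl)-3-oxotrideca-6,10-dienoate (C2 unassigned), via dilithium dianion 8 (not isolated)
Conditions: LDA (2.1 equiv), THF, 0 °C; then 4, 0 °C; AcOH quench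
Reagents that add atoms: none
Why: β-Keto ester dianion alkylation; the terminal (γ) carbanion is the more nucleophilic site and displaces the primary allylic bromide by direct substitution, which joins what become C2 and C1 without touching the E-alkenes.

Step 6
Reactants: 9 keto ester polyene
Product: 10 (−)-8-phenylmenthyl 13,13-ethylenedioxy-3-oxo-14,15-dinorlabd-8(17)-en-19-oate (4α-methyl, 4β-ester, 5α-H, 9β side chain, 10β-methyl)
Conditions: Mn(OAc)3·2H2O (2.2 equiv), Cu(OAc)2·H2O (1 equiv), degassed AcOH, rt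
Reagents that add atoms: none
Why: Mn(OAc)3 forms the manganese enolate of the β-keto ester and electron transfer releases the electrophilic tertiary C4 radical, which adds to C5 of the C5=C10 alkene; the tertiary C10 radical then adds to C9 of the C8=C9 alkene, and the tertiary C8 radical is oxidised by Cu(OAc)2 to an alkene through an alkylcopper intermediate, the monovalent copper being re-oxidised by the second equivalent of Mn(OAc)3. The closest known reaction type is the Mn(OAc)3/Cu(OAc)2 oxidative free-radical polycyclisation of unsaturated α-alkyl β-keto esters, including 8-phenylmenthyl esters. Ring A closes 6-endo-trig (C4–C5) and ring B closes 6-endo-trig (C9–C10), each attack going to the less substituted alkene carbon and leaving a tertiary radical. C5, C10 and C9 follow from chair–chair folding of the E,E-diene (trans ring fusion, 10β-methyl, equatorial 9β side chain), C4 from the preference of these radicals for the transition state with the ketone in the ring and the ester axial, and the absolute sense from the phenyl ring of the auxiliary lying over one face of the radical so that C5 bonds from the open face. The step needs both additions to outrun oxidation of the intermediate radicals, which the fast 6-endo additions to trisubstituted alkenes should secure, and it needs C13 to be saturated (the dioxolane, expected to survive the acetate-rich medium at room temperature) so that no third ring forms. The alkene position is the one outcome not controlled: the alkylcopper intermediate should lose hydrogen mainly from the unhindered C17 methyl, so the 8(17)-ene 10 is taken as the product, and the 7-ene 11 that forms beside it by loss of H7 is carried along with 10 into step 7, where the mixture converges on 11.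

Step 7
Reactants: 10 8(17)-ene keto ester (used as the crude mixture of alkene regioisomers from step 6)
Product: 11 (−)-8-phenylmenthyl 13,13-ethylenedioxy-3-oxo-14,15-dinorlabd-7-en-19-oate
Conditions: Co(salen)Cl (3 mol %; salen = N,N′-bis(3,5-di-tert-butylsalicylidene)cyclohexane-1,2-diaminate), PhSiH3 (6 mol %), benzene, rt
Reagents that add atoms: none
Why: Cobalt hydride hydrogen-atom-transfer alkene isomerisation: hydrogen is delivered to C17 to give the tertiary C8 radical, and the divalent cobalt complex should take hydrogen back from the accessible C7 methylene and not from the shielded C9 methine next to quaternary C10, so the exocyclic alkene moves one position into ring B while the slower-reacting trisubstituted 7-ene already present, the ketone, the ketal and the ester are left alone by the catalytic silane; the minor C4 diastereomer from step 6 is removed by chromatography here.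

Step 8
Reactants: 11 keto ester
Product: 13 (−)-8-phenylmenthyl 13,13-ethylenedioxy-3-(trifluoromethanesulfonyloxy)-14,15-dinorlabda-2,7-dien-19-oate, via potassium enolate 12 (not isolated)
Conditions: KHMDS, THF, −78 °C; then PhNTf2, −78 to 0 °C
Reagents that add atoms: N-phenylbis(trifluoromethanesulfonimide) O=S(=O)(N(c1ccccc1)S(=O)(=O)C(F)(F)F)C(F)(F)F
Why: Enol triflate formation; the C3 ketone can enolise only towards C2 because C4 is quaternary, and the hindered ester has no α-hydrogen, so a single enolate is O-sulfonylated.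

Step 9
Reactants: 13 enol triflate
Product: 14 (−)-8-phenylmenthyl 13,13-ethylenedioxy-14,15-dinorlabda-2,7-dien-19-oate
Conditions: Pd(OAc)2 (5 mol %), PPh3, HCO2H, n-Bu3N, DMF, 60 °C
Reagents that add atoms: none
Why: Palladium-catalysed formate reduction of an enol triflate: zerovalent palladium inserts into the C3–O bond, formate exchanges for triflate and loses CO2 to give a palladium hydride, and reductive elimination leaves the C2=C3 alkene, a reaction well established for hindered 4,4-disubstituted 3-ketone triflates.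

Step 10
Reactants: 14 2,7-diene
Product: 16 (−)-8-phenylmenthyl 13,13-ethylenedioxy-2α-hydroxy-14,15-dinorlabd-7-en-19-oate, via C2 alkylborane 15 (not isolated)
Conditions: 9-BBN, THF, 65 °C; then NaOH, H2O2, H2O, 0 °C to rt
Reagents that add atoms: hydrogen peroxide OO (9-BBN, C1CC2CCCC(C1)B2, leaves atoms only in intermediate 15)
Why: Hydroboration–oxidation: the bulky borane should react with the cis-disubstituted C2=C3 alkene much faster than with the trisubstituted ring B alkene, boron goes to C2 because C3 is flanked by quaternary C4, and it approaches the α face away from the axial 10β-methyl and 4β-ester, so oxidation with retention gives the equatorial 2α-alcohol.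

Step 11
Reactants: 16 hydroxy ketal
Product: 17 (−)-8-phenylmenthyl 2α-hydroxy-13-oxo-14,15-dinorlabd-7-en-19-oate
Conditions: 1 M HCl, THF, rt
Reagents that add atoms: water O
Why: Acid hydrolysis of the dioxolane; dilute acid at room temperature should not move the ring B alkene or touch the hindered ester, and it is placed before silylation so that no silyl ether meets aqueous acid.

Step 12
Reactants: 17 hydroxy ketone
Product: 18 (−)-8-phenylmenthyl 2α-(tert-butyldimethylsilyloxy)-13-oxo-14,15-dinorlabd-7-en-19-oate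
Conditions: TBSCl, imidazole, DMF, rt
Reagents that add atoms: tert-butyldimethylsilyl chloride CC(C)(C)[Si](C)(C)Cl
Why: Silylation of an unhindered equatorial secondary alcohol; the ether keeps O2 apart from O15 and O19 through reduction and both acylations.

Step 13
Reactants: 18 silyloxy ketone
Product: 19 15-ethyl 19-[(−)-8-phenylmenthyl] (13E)-2α-(tert-butyldimethylsilyloxy)labda-7,13-diene-15,19-dioate
Conditions: (EtO)2P(O)CH2CO2Et, NaH, THF, 0 to 50 °C
Reagents that add atoms: triethyl phosphonoacetate CCOC(=O)CP(=O)(OCC)OCC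
Why: Horner–Wadsworth–Emmons olefination of the only ketone adds C14 and C15; the 13E enoate should predominate because the ester sits anti to the larger C12 chain in the favoured oxaphosphetane, and the minor 13Z isomer is removed by chromatography.

Step 14
Reactants: 19 diester
Product: 20 (13E)-2α-(tert-butyldimethylsilyloxy)labda-7,13-diene-15,19-diol
Conditions: LiAlH4, THF, 0 to 50 °C; aq. NaOH work-up
Reagents that add atoms: none
Why: Hydride reduction of both esters in one operation: the enoate gives the allylic alcohol by 1,2-reduction and the hindered axial C19 ester is reduced on warming, which also returns the auxiliary 6 for re-use; the silyl ether and the isolated alkenes are inert.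

Step 15
Reactants: 20 diol
Product: 21 (13E)-2α-(tert-butyldimethylsilyloxy)-19-hydroxylabda-7,13-dien-15-yl methyl succinate
Conditions: methyl 4-chloro-4-oxobutanoate (1.05 equiv), pyridine, CH2Cl2, −40 °C
Reagents that add atoms: methyl 4-chloro-4-oxobutanoate COC(=O)CCC(=O)Cl
Why: Rate-controlled acylation; the unhindered primary allylic C15 alcohol should react far faster with the acid chloride at low temperature than the axial neopentyl C19 alcohol on quaternary C4.

Step 16
Reactants: 21 monoester
Product: 22 (13E)-2α-(tert-butyldimethylsilyloxy)-19-(3-methylbutanoyloxy)labda-7,13-dien-15-yl methyl succinate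
Conditions: isovaleryl chloride, Et3N, DMAP (cat.), CH2Cl2, rt
Reagents that add atoms: isovaleryl chloride CC(C)CC(=O)Cl
Why: DMAP-catalysed acylation of the remaining, hindered primary alcohol through the acylpyridinium ion; no other free hydroxyl is present.

Step 17
Reactants: 22 silyl ether
Product: 23 CNP0118741.1, (13E)-2α-hydroxy-19-(3-methylbutanoyloxy)labda-7,13-dien-15-yl methyl succinate
Conditions: HF·pyridine, THF, 0 °C to rt
Reagents that add atoms: none
Why: Fluoride cleavage of the silyl ether under mildly acidic, non-nucleophilic conditions that should leave the three esters and the allylic C15–O bond intact; the 2α-hydroxyl and the C19 ester lie on opposite faces of ring A, so acyl migration is not expected.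

**Compound list**

1 | geranylacetone | CC(C)=CCC/C(C)=C/CCC(C)=O | starting material
2 | geranylacetone ethylene ketal | CC(C)=CCC/C(C)=C/CCC1(C)OCCO1 | intermediate
3 | (2E,6E)-2,6-dimethyl-9-(2-methyl-1,3-dioxolan-2-yl)nona-2,6-dien-1-ol | OC/C(C)=C/CC/C(C)=C/CCC1(C)OCCO1 | intermediate
4 | 2-[(3E,7E)-9-bromo-4,8-dimethylnona-3,7-dienyl]-2-methyl-1,3-dioxolane | BrC/C(C)=C/CC/C(C)=C/CCC1(C)OCCO1 | intermediate
5 | ethyl 2-methylacetoacetate | CCOC(=O)C(C)C(C)=O | starting material
6 | (−)-8-phenylmenthol | C[C@@H]1CC[C@H]([C@@H](C1)O)C(C)(C)c1ccccc1 | starting material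
7 | (−)-8-phenylmenthyl 2-methyl-3-oxobutanoate | CC(=O)C(C)C(=O)O[C@@H]1C[C@H](C)CC[C@H]1C(C)(C)c1ccccc1 | intermediate
8 | dilithium dianion of 7 (not isolated) | [Li+].[Li+].[CH2-]C(=O)[C-](C)C(=O)O[C@@H]1C[C@H](C)CC[C@H]1C(C)(C)c1ccccc1 | intermediate
9 | (−)-8-phenylmenthyl (6E,10E)-2,6,10-trimethyl-13-(2-methyl-1,3-dioxolan-2-yl)-3-oxotrideca-6,10-dienoate | CC(C(=O)O[C@@H]1C[C@H](C)CC[C@H]1C(C)(C)c1ccccc1)C(=O)CC/C(C)=C/CC/C(C)=C/CCC1(C)OCCO1 | intermediate
10 | (−)-8-phenylmenthyl 13,13-ethylenedioxy-3-oxo-14,15-dinorlabd-8(17)-en-19-oate | CC3(OCCO3)CC[C@H]1C(=C)CC[C@H]2[C@@](C)(C(=O)O[C@@H]4C[C@H](C)CC[C@H]4C(C)(C)c4ccccc4)C(=O)CC[C@]12C | intermediate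
11 | (−)-8-phenylmenthyl 13,13-ethylenedioxy-3-oxo-14,15-dinorlabd-7-en-19-oate | CC3(OCCO3)CC[C@H]1C(C)=CC[C@H]2[C@@](C)(C(=O)O[C@@H]4C[C@H](C)CC[C@H]4C(C)(C)c4ccccc4)C(=O)CC[C@]12C | intermediate
12 | potassium C2–C3 enolate of 11 (not isolated) | [K+].CC3(OCCO3)CC[C@H]1C(C)=CC[C@H]2[C@@](C)(C(=O)O[C@@H]4C[C@H](C)CC[C@H]4C(C)(C)c4ccccc4)C([O-])=CC[C@]12C | intermediate
13 | (−)-8-phenylmenthyl 13,13-ethylenedioxy-3-(trifluoromethanesulfonyloxy)-14,15-dinorlabda-2,7-dien-19-oate | CC3(OCCO3)CC[C@H]1C(C)=CC[C@H]2[C@@](C)(C(=O)O[C@@H]4C[C@H](C)CC[C@H]4C(C)(C)c4ccccc4)C(OS(=O)(=O)C(F)(F)F)=CC[C@]12C | intermediate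
14 | (−)-8-phenylmenthyl 13,13-ethylenedioxy-14,15-dinorlabda-2,7-dien-19-oate | CC3(OCCO3)CC[C@H]1C(C)=CC[C@H]2[C@@](C)(C(=O)O[C@@H]4C[C@H](C)CC[C@H]4C(C)(C)c4ccccc4)C=CC[C@]12C | intermediate
15 | 2α-(9-borabicyclo[3.3.1]nonan-9-yl) adduct of 14 (not isolated) | CC3(OCCO3)CC[C@H]1C(C)=CC[C@H]2[C@@](C)(C(=O)O[C@@H]4C[C@H](C)CC[C@H]4C(C)(C)c4ccccc4)C[C@H](B5C6CCCC5CCC6)C[C@]12C | intermediate
16 | (−)-8-phenylmenthyl 13,13-ethylenedioxy-2α-hydroxy-14,15-dinorlabd-7-en-19-oate | CC3(OCCO3)CC[C@H]1C(C)=CC[C@H]2[C@@](C)(C(=O)O[C@@H]4C[C@H](C)CC[C@H]4C(C)(C)c4ccccc4)C[C@H](O)C[C@]12C | intermediate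
17 | (−)-8-phenylmenthyl 2α-hydroxy-13-oxo-14,15-dinorlabd-7-en-19-oate | CC(=O)CC[C@H]1C(C)=CC[C@H]2[C@@](C)(C(=O)O[C@@H]3C[C@H](C)CC[C@H]3C(C)(C)c3ccccc3)C[C@H](O)C[C@]12C | intermediate
18 | (−)-8-phenylmenthyl 2α-(tert-butyldimethylsilyloxy)-13-oxo-14,15-dinorlabd-7-en-19-oate | CC(=O)CC[C@H]1C(C)=CC[C@H]2[C@@](C)(C(=O)O[C@@H]3C[C@H](C)CC[C@H]3C(C)(C)c3ccccc3)C[C@H](O[Si](C)(C)C(C)(C)C)C[C@]12C | intermediate
19 | 15-ethyl 19-[(−)-8-phenylmenthyl] (13E)-2α-(tert-butyldimethylsilyloxy)labda-7,13-diene-15,19-dioate | CCOC(=O)/C=C(\C)CC[C@H]1C(C)=CC[C@H]2[C@@](C)(C(=O)O[C@@H]3C[C@H](C)CC[C@H]3C(C)(C)c3ccccc3)C[C@H](O[Si](C)(C)C(C)(C)C)C[C@]12C | intermediate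
20 | (13E)-2α-(tert-butyldimethylsilyloxy)labda-7,13-diene-15,19-diol | OC/C=C(\C)CC[C@H]1C(C)=CC[C@H]2[C@@](C)(CO)C[C@H](O[Si](C)(C)C(C)(C)C)C[C@]12C | intermediate
21 | (13E)-2α-(tert-butyldimethylsilyloxy)-19-hydroxylabda-7,13-dien-15-yl methyl succinate | COC(=O)CCC(=O)OC/C=C(\C)CC[C@H]1C(C)=CC[C@H]2[C@@](C)(CO)C[C@H](O[Si](C)(C)C(C)(C)C)C[C@]12C | intermediate
22 | (13E)-2α-(tert-butyldimethylsilyloxy)-19-(3-methylbutanoyloxy)labda-7,13-dien-15-yl methyl succinate | COC(=O)CCC(=O)OC/C=C(\C)CC[C@H]1C(C)=CC[C@H]2[C@@](C)(COC(=O)CC(C)C)C[C@H](O[Si](C)(C)C(C)(C)C)C[C@]12C | intermediate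
23 | CNP0118741.1 | COC(=O)CCC(=O)OC/C=C(\C)CC[C@H]1C(C)=CC[C@H]2[C@@](C)(COC(=O)CC(C)C)C[C@H](O)C[C@]12C | target

**Step count**

Total: 17 steps. Longest linear sequence: 16 steps (steps 1–3 and 5–17 from geranylacetone); step 4 is the side branch.

**Steps most likely to fail**

1. Step 6. The phenyl ring of the auxiliary may discriminate poorly between the two faces of the conformationally free C4 radical in acetic acid, and the dioxolane may be partly lost to the wet acidic medium. The fallback moves the stereocontrol to a lanthanide chelate on a substrate without the ketal and puts the ketal on only after the rings are formed. It sets out from 9: the ketal is hydrolysed (PPTS, acetone–water) to the free methyl ketone precursor F1. F1 is cyclised with Mn(OAc)3·2H2O, Cu(OAc)2·H2O and Yb(OTf)3 in CF3CH2OH at 0 °C, where chelation of both carbonyls fixes the radical under the phenyl ring, to give the 3,13-dioxo 8(17)-ene ester F2 together with its 7-ene isomer F3. F2 is converged on F3 under the conditions of step 7. The unhindered C13 ketone of F3 is then ketalised selectively (ethylene glycol, PPTS, benzene, Dean–Stark; the C3 ketone next to quaternary C4 should not react), and the route is rejoined at 11.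

2. Step 7. Hydrogen return may take place from C9 as well as from C7, which would give the tetrasubstituted 8-ene, or the isomerisation may stall. The fallback places the alkene by enolate regiochemistry instead. It sets out from 10, freed on AgNO3-impregnated silica from the portion of 11 formed in step 6 (that portion goes through steps 8 and 9 as written). Treatment with KHMDS and PhNTf2 gives the exocyclic-alkene enol triflate F4. Ozonolysis of the electron-rich 1,1-disubstituted alkene (O3, CH2Cl2, −78 °C, then Me2S) gives the 17-nor 8-ketone triflate F5. Formate reduction under the conditions of step 9 gives the 2-en-8-one F6. Kinetic enolisation towards the C7 methylene (KHMDS, PhNTf2, −78 °C) gives the 8-triflyloxy 2,7-diene F7. Negishi coupling with MeZnCl and Pd(PPh3)4 in THF installs C17, and the route is rejoined at 14.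

3. Step 10. The borane may also attack the ring B alkene, or deliver boron to C3. The fallback oxygenates C2 at the ketone stage and removes the C3 oxygen afterwards, so that no alkene needs to be hydroborated. It sets out from 11: the potassium enolate (KHMDS, THF, −78 °C) is hydroxylated from the α face with 2-(phenylsulfonyl)-3-phenyloxaziridine to give the 2α-hydroxy 3-ketone F8, which is silylated (TBSCl, imidazole) to the silyloxy ketone F9. NaBH4 in MeOH gives the 3-alcohol F10 (3β expected; either epimer serves). Phenyl chlorothionoformate, pyridine and DMAP give the thionocarbonate F11, and Barton–McCombie deoxygenation (Bu3SnH, AIBN, toluene, 100 °C) gives the 2α-silyloxy ketal F12. Mild ketal hydrolysis (PPTS, acetone–water, 50 °C) rejoins the route at 18.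

**Further compounds**

F1 | step 6 | (−)-8-phenylmenthyl (6E,10E)-2,6,10-trimethyl-3,14-dioxopentadeca-6,10-dienoate | CC(C(=O)O[C@@H]1C[C@H](C)CC[C@H]1C(C)(C)c1ccccc1)C(=O)CC/C(C)=C/CC/C(C)=C/CCC(C)=O
F2 | step 6 | (−)-8-phenylmenthyl 3,13-dioxo-14,15-dinorlabd-8(17)-en-19-oate | CC(=O)CC[C@H]1C(=C)CC[C@H]2[C@@](C)(C(=O)O[C@@H]3C[C@H](C)CC[C@H]3C(C)(C)c3ccccc3)C(=O)CC[C@]12C
F3 | step 6 | (−)-8-phenylmenthyl 3,13-dioxo-14,15-dinorlabd-7-en-19-oate | CC(=O)CC[C@H]1C(C)=CC[C@H]2[C@@](C)(C(=O)O[C@@H]3C[C@H](C)CC[C@H]3C(C)(C)c3ccccc3)C(=O)CC[C@]12C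
F4 | step 7 | (−)-8-phenylmenthyl 13,13-ethylenedioxy-3-(trifluoromethanesulfonyloxy)-14,15-dinorlabda-2,8(17)-dien-19-oate | CC3(OCCO3)CC[C@H]1C(=C)CC[C@H]2[C@@](C)(C(=O)O[C@@H]4C[C@H](C)CC[C@H]4C(C)(C)c4ccccc4)C(OS(=O)(=O)C(F)(F)F)=CC[C@]12C
F5 | step 7 | (−)-8-phenylmenthyl 13,13-ethylenedioxy-8-oxo-3-(trifluoromethanesulfonyloxy)-14,15,17-trinorlabd-2-en-19-oate | CC3(OCCO3)CC[C@H]1C(=O)CC[C@H]2[C@@](C)(C(=O)O[C@@H]4C[C@H](C)CC[C@H]4C(C)(C)c4ccccc4)C(OS(=O)(=O)C(F)(F)F)=CC[C@]12C
F6 | step 7 | (−)-8-phenylmenthyl 13,13-ethylenedioxy-8-oxo-14,15,17-trinorlabd-2-en-19-oate | CC3(OCCO3)CC[C@H]1C(=O)CC[C@H]2[C@@](C)(C(=O)O[C@@H]4C[C@H](C)CC[C@H]4C(C)(C)c4ccccc4)C=CC[C@]12C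
F7 | step 7 | (−)-8-phenylmenthyl 13,13-ethylenedioxy-8-(trifluoromethanesulfonyloxy)-14,15,17-trinorlabda-2,7-dien-19-oate | CC3(OCCO3)CC[C@H]1C(OS(=O)(=O)C(F)(F)F)=CC[C@H]2[C@@](C)(C(=O)O[C@@H]4C[C@H](C)CC[C@H]4C(C)(C)c4ccccc4)C=CC[C@]12C
F8 | step 10 | (−)-8-phenylmenthyl 13,13-ethylenedioxy-2α-hydroxy-3-oxo-14,15-dinorlabd-7-en-19-oate | CC3(OCCO3)CC[C@H]1C(C)=CC[C@H]2[C@@](C)(C(=O)O[C@@H]4C[C@H](C)CC[C@H]4C(C)(C)c4ccccc4)C(=O)[C@H](O)C[C@]12C
F9 | step 10 | (−)-8-phenylmenthyl 2α-(tert-butyldimethylsilyloxy)-13,13-ethylenedioxy-3-oxo-14,15-dinorlabd-7-en-19-oate | CC3(OCCO3)CC[C@H]1C(C)=CC[C@H]2[C@@](C)(C(=O)O[C@@H]4C[C@H](C)CC[C@H]4C(C)(C)c4ccccc4)C(=O)[C@H](O[Si](C)(C)C(C)(C)C)C[C@]12C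
F10 | step 10 | (−)-8-phenylmenthyl 2α-(tert-butyldimethylsilyloxy)-13,13-ethylenedioxy-3β-hydroxy-14,15-dinorlabd-7-en-19-oate | CC3(OCCO3)CC[C@H]1C(C)=CC[C@H]2[C@@](C)(C(=O)O[C@@H]4C[C@H](C)CC[C@H]4C(C)(C)c4ccccc4)[C@@H](O)[C@H](O[Si](C)(C)C(C)(C)C)C[C@]12C
F11 | step 10 | (−)-8-phenylmenthyl 2α-(tert-butyldimethylsilyloxy)-13,13-ethylenedioxy-3β-(phenoxythiocarbonyloxy)-14,15-dinorlabd-7-en-19-oate | CC3(OCCO3)CC[C@H]1C(C)=CC[C@H]2[C@@](C)(C(=O)O[C@@H]4C[C@H](C)CC[C@H]4C(C)(C)c4ccccc4)[C@@H](OC(=S)Oc5ccccc5)[C@H](O[Si](C)(C)C(C)(C)C)C[C@]12C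
F12 | step 10 | (−)-8-phenylmenthyl 2α-(tert-butyldimethylsilyloxy)-13,13-ethylenedioxy-14,15-dinorlabd-7-en-19-oate | CC3(OCCO3)CC[C@H]1C(C)=CC[C@H]2[C@@](C)(C(=O)O[C@@H]4C[C@H](C)CC[C@H]4C(C)(C)c4ccccc4)C[C@H](O[Si](C)(C)C(C)(C)C)C[C@]12C
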